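**Plan**

1. Retrosynthesis first undoes the late adjustments: the C1–OCH3 bond, the hydrogens of the C5 ethylene bridge and the four outer phenolic hydrogens (carried as benzyl ethers), leaving a mirror-symmetric 5-styrylresorcinol.
2. Enabling feature: the central benzene ring (C1 OMe, C3 OH, 4-hydroxybenzyl CH2 on C2, C4 and C6, the two-carbon bridge on C5) is a folded 1,3,5-triketone whose C5 is a carbonyl carbon with a non-enolizable exocyclic neighbour. The ring is cut at C5–C6 and C4–C5.
3. This leaves a cinnamoyl Weinreb amide (cut at its C=C bond) and a 4-benzylated 1,7-diarylheptane-3,5-dione, itself cut at its three benzylic CH2–C bonds to pentane-2,4-dione and one benzylic bromide.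
4. Forward: two terminal and one central C-benzylation of pentane-2,4-dione build the chain; the amide is attached and the chain folds to the only new ring (the central arene) in one operation; mono-O-methylation and one hydrogenation finish.
5. Stereochemistry: the target has no stereogenic element; the E double bond from the olefination is a spectator and is saturated at the end.

Key step: step 4

Remark: the target has no stereocentre and no stereogenic double bond, so "single enantiomer" is read as the one achiral compound. β-Dicarbonyl compounds are drawn as keto forms although largely enolized, and 9 and 10 are drawn without configuration because their sp3 centres are epimerizable and vanish on aromatization.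

**Route**

Step 1
Reactants: 1 pentane-2,4-dione; 2 1-(benzyloxy)-4-(bromomethyl)benzene (2 equiv)
Product: 4 1,7-bis[4-(benzyloxy)phenyl]heptane-3,5-dione, via monobenzylated dione 3 (not isolated)
Conditions: LDA (2.1 equiv), THF, 0 °C; 2 (1.0 equiv), 0 °C; LDA (1.05 equiv), 0 °C; 2 (1.0 equiv), 0 °C → rt; 1 M HCl
Reagents that add atoms: none
Why: Terminal (γ) alkylation of a β-diketone dianion: the less stabilized methyl carbanion is the nucleophilic site and is benzylated by the SN2-reactive bromide, and re-deprotonation of the lithium enolate of 3 occurs at the remaining methyl group in preference to the substituted methylene, so the second benzylation should give the symmetric dione.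

Step 2
Reactants: 4 1,7-bis[4-(benzyloxy)phenyl]heptane-3,5-dione; 2 1-(benzyloxy)-4-(bromomethyl)benzene
Product: 5 4-[4-(benzyloxy)benzyl]-1,7-bis[4-(benzyloxy)phenyl]heptane-3,5-dione
Conditions: 2 (1.0 equiv), K2CO3, acetone, reflux
Reagents that add atoms: none
Why: C-Alkylation of a β-diketone enolate: the soft, delocalized potassium enolate of 4 reacts at the central carbon with the benzylic bromide under classical carbonate/acetone conditions, and one equivalent of electrophile keeps a second alkylation at C4 low.

Step 3
Reactants: 6 3-(benzyloxy)benzaldehyde; 7 diethyl {2-[methoxy(methyl)amino]-2-oxoethyl}phosphonate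
Product: 8 (E)-3-[3-(benzyloxy)phenyl]-N-methoxy-N-methylprop-2-enamide
Conditions: NaH, THF, 0 °C → rt
Reagents that add atoms: none
Why: Horner–Wadsworth–Emmons olefination: the stabilized phosphonate anion adds reversibly to the non-enolizable aryl aldehyde and elimination through the more stable oxaphosphetane should deliver the E-enamide, whose geometry is in any case erased by the final hydrogenation.

Step 4
Reactants: 5 4-[4-(benzyloxy)benzyl]-1,7-bis[4-(benzyloxy)phenyl]heptane-3,5-dione; 8 (E)-3-[3-(benzyloxy)phenyl]-N-methoxy-N-methylprop-2-enamide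
Product: 11 2,4,6-tris[4-(benzyloxy)benzyl]-5-{(E)-2-[3-(benzyloxy)phenyl]ethenyl}benzene-1,3-diol, via triketone 9 (not isolated), via cyclic aldol 10 (not isolated)
Conditions: 5 (1.1 equiv), LDA (2.3 equiv), THF, −78 → 0 °C; 8 (1.0 equiv), −78 → 0 °C; then degassed MeOH/2 M aq. KOH, 0 → 50 °C; 1 M HCl
Reagents that add atoms: none
Why: Two equivalents of LDA convert 5 into its dianion (C4 enolate plus one terminal α-carbanion, the two terminal methylenes being equivalent), and the terminal carbanion adds 1,2 to the Weinreb amide to make the future C5–C6 bond, the lithium-chelated tetrahedral adduct persisting until the protic quench so that neither over-addition nor proton transfer to unreacted dianion can occur. Methanolic KOH then releases triketone 9, whose remaining terminal CH2 (future C4) adds as its enolate to the cinnamoyl carbonyl (future C5) in a 6-(enolendo)-exo-trig aldol to give 10, and β-elimination of water followed by enolization of the two ring ketones delivers the aromatic resorcinol 11. The closest known reaction types are the γ-acylation of β-diketone dianions and the base-mediated aldol aromatization of 1,3,5-triketones to resorcinols (heptane-2,4,6-trione to orcinol), the laboratory counterpart of the folding used by stilbene and bibenzyl synthases. No stereocentre remains, since the epimerizable centres of 9 and 10 are erased on aromatization and the E double bond is not touched. The step needs one direction of folding and C- rather than O-cyclization: the first is secured because the cinnamoyl carbonyl has a vinylic, non-enolizable α-carbon and can only act as acceptor, leaving the terminal CH2 (future C4) as the sole nucleophile able to form a six-membered carbocycle, and the second because alkaline rather than acidic conditions favour the aldol over 4-pyranone formation. Conjugate addition to the styryl unit is disfavoured by the low Michael reactivity of the Weinreb amide and, after the quench, by the enolate character of the triketone.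

Step 5
Reactants: 11 2,4,6-tris[4-(benzyloxy)benzyl]-5-{(E)-2-[3-(benzyloxy)phenyl]ethenyl}benzene-1,3-diol
Product: 12 2,4,6-tris[4-(benzyloxy)benzyl]-3-{(E)-2-[3-(benzyloxy)phenyl]ethenyl}-5-methoxyphenol
Conditions: MeI (1.0 equiv), K2CO3 (1.0 equiv), DMF, rt; recovered 11 recycled
Reagents that add atoms: iodomethane, CI
Why: Williamson ether synthesis on a phenoxide: only the two central hydroxyls are free, they are interchanged by the mirror plane through C2 and C5 so that a single monoether is possible, and limiting base and iodomethane should hold the diether back.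

Step 6
Reactants: 12 2,4,6-tris[4-(benzyloxy)benzyl]-3-{(E)-2-[3-(benzyloxy)phenyl]ethenyl}-5-methoxyphenol
Product: 13 2,4,6-tris(4-hydroxybenzyl)-5-[2-(3-hydroxyphenyl)ethyl]-3-methoxyphenol
Conditions: H2 (1 atm), 10% Pd/C, EtOAc/MeOH, rt
Reagents that add atoms: none
Why: Heterogeneous catalytic hydrogenation and hydrogenolysis: palladium on carbon should saturate the disubstituted styryl double bond and cleave the four aryl benzyl ethers in one operation, while the aryl methyl ether, the diarylmethane C–C bonds and the arenes are inert at 1 atm.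

**Compound list**

1 | pentane-2,4-dione | CC(=O)CC(C)=O | starting material
2 | 1-(benzyloxy)-4-(bromomethyl)benzene | BrCc1ccc(OCc2ccccc2)cc1 | starting material
3 | 6-[4-(benzyloxy)phenyl]hexane-2,4-dione | CC(=O)CC(=O)CCc1ccc(OCc2ccccc2)cc1 | intermediate (not isolated)
4 | 1,7-bis[4-(benzyloxy)phenyl]heptane-3,5-dione | O=C(CCc1ccc(OCc2ccccc2)cc1)CC(=O)CCc1ccc(OCc2ccccc2)cc1 | intermediate
5 | 4-[4-(benzyloxy)benzyl]-1,7-bis[4-(benzyloxy)phenyl]heptane-3,5-dione | O=C(CCc1ccc(OCc2ccccc2)cc1)C(Cc1ccc(OCc2ccccc2)cc1)C(=O)CCc1ccc(OCc2ccccc2)cc1 | intermediate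
6 | 3-(benzyloxy)benzaldehyde | O=Cc1cccc(OCc2ccccc2)c1 | starting material
7 | diethyl {2-[methoxy(methyl)amino]-2-oxoethyl}phosphonate | CCOP(=O)(CC(=O)N(C)OC)OCC | starting material
8 | (E)-3-[3-(benzyloxy)phenyl]-N-methoxy-N-methylprop-2-enamide | CON(C)C(=O)/C=C/c1cccc(OCc2ccccc2)c1 | intermediate
9 | (1E)-4,6-bis[4-(benzyloxy)benzyl]-1-[3-(benzyloxy)phenyl]-9-[4-(benzyloxy)phenyl]non-1-ene-3,5,7-trione (diastereomer and enol mixture) | O=C(/C=C/c1cccc(OCc2ccccc2)c1)C(Cc1ccc(OCc2ccccc2)cc1)C(=O)C(Cc1ccc(OCc2ccccc2)cc1)C(=O)CCc1ccc(OCc2ccccc2)cc1 | intermediate (not isolated)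
10 | 2,4,6-tris[4-(benzyloxy)benzyl]-5-{(E)-2-[3-(benzyloxy)phenyl]ethenyl}-5-hydroxycyclohexane-1,3-dione (diastereomer mixture) | OC1(/C=C/c2cccc(OCc3ccccc3)c2)C(Cc2ccc(OCc3ccccc3)cc2)C(=O)C(Cc2ccc(OCc3ccccc3)cc2)C(=O)C1Cc1ccc(OCc2ccccc2)cc1 | intermediate (not isolated)
11 | 2,4,6-tris[4-(benzyloxy)benzyl]-5-{(E)-2-[3-(benzyloxy)phenyl]ethenyl}benzene-1,3-diol | Oc1c(Cc2ccc(OCc3ccccc3)cc2)c(O)c(Cc2ccc(OCc3ccccc3)cc2)c(/C=C/c2cccc(OCc3ccccc3)c2)c1Cc1ccc(OCc2ccccc2)cc1 | intermediate
12 | 2,4,6-tris[4-(benzyloxy)benzyl]-3-{(E)-2-[3-(benzyloxy)phenyl]ethenyl}-5-methoxyphenol | COc1c(Cc2ccc(OCc3ccccc3)cc2)c(O)c(Cc2ccc(OCc3ccccc3)cc2)c(/C=C/c2cccc(OCc3ccccc3)c2)c1Cc1ccc(OCc2ccccc2)cc1 | intermediate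
13 | 2,4,6-tris(4-hydroxybenzyl)-5-[2-(3-hydroxyphenyl)ethyl]-3-methoxyphenol | COc1c(Cc2ccc(O)cc2)c(O)c(Cc2ccc(O)cc2)c(CCc2cccc(O)c2)c1Cc1ccc(O)cc1 | target

**Count**

Total steps: 6. Longest linear sequence: 5 (steps 1, 2, 4, 5, 6); step 3 is a one-step side branch.

**Steps most likely to fail**

Step 4. The dianion may add in conjugate fashion to the cinnamoyl acceptor, or the hindered secondary carbanion may acylate too slowly. During the alkaline stage, retro-Claisen cleavage or closure through oxygen (oxa-Michael addition of an enol oxygen to the styryl ketone, or pyranone formation) may outrun the aldol. The fallback sets out from 5 and 8 and returns at 11. Amide 8 is reduced with DIBAL-H (THF, −78 °C) to (E)-3-[3-(benzyloxy)phenyl]prop-2-enal F1. The dianion of 5 (LDA, THF, −78 °C) is added to this aldehyde, which is far more electrophilic than the amide and reacts 1,2, giving (1E)-4,6-bis[4-(benzyloxy)benzyl]-1-[3-(benzyloxy)phenyl]-9-[4-(benzyloxy)phenyl]-3-hydroxynon-1-ene-5,7-dione F2. Oxidation of the allylic alcohol (MnO2, CH2Cl2, or Dess–Martin periodinane) gives triketone 9, now isolated. It is then cyclized on its own under separately tuned mild base (aq. KOH/MeOH or a pH 9–10 buffer) through 10 to 11. The same two ring bonds are formed.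

Step 5. Both hydroxyls react at the same rate, so conversion to the monoether competes with over-methylation and leaves starting diol, and the doubly ortho-substituted phenoxide may alkylate sluggishly. The fallback sets out from 11 and returns at 13. Exhaustive methylation (excess MeI, K2CO3, DMF) gives 1,3,5-tris[4-(benzyloxy)benzyl]-2-{(E)-2-[3-(benzyloxy)phenyl]ethenyl}-4,6-dimethoxybenzene F3. Hydrogenation (H2, Pd/C) gives 3-{2-[2,4,6-tris(4-hydroxybenzyl)-3,5-dimethoxyphenyl]ethyl}phenol F4. Sodium ethanethiolate (excess, DMF, 120–140 °C) then removes one methyl group only, because the phenoxide formed on the central ring deactivates the second methoxy group toward SN2 cleavage (the classical mono-demethylation of resorcinol dimethyl ethers), giving 13. The thiolate step is placed after hydrogenolysis because aryl benzyl ethers would not survive it.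

Step 1. Site control may be lost in the one-pot double alkylation: proton exchange between dianion and product enolates can lead to benzylation at an already substituted terminus or at C3, giving mixtures of mono-, di- and tri-benzylated diones. The fallback sets out from 1 and returns at 4. A boron-templated double aldol condensation of 1 with commercial 4-(benzyloxy)benzaldehyde (O=Cc1ccc(OCc2ccccc2)cc1; B2O3, B(On-Bu)3, n-BuNH2, EtOAc, 70 °C, then dilute HCl) gives (1E,6E)-1,7-bis[4-(benzyloxy)phenyl]hepta-1,6-diene-3,5-dione F5. Both C=C bonds are then hydrogenated over Pd/C poisoned with diphenyl sulfide (or with (Ph3P)3RhCl/H2), conditions that spare aryl benzyl ethers and ketones, to give 4.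

**Further compounds**

F1 | step 4 | (E)-3-[3-(benzyloxy)phenyl]prop-2-enal | O=C/C=C/c1cccc(OCc2ccccc2)c1
F2 | step 4 | (1E)-4,6-bis[4-(benzyloxy)benzyl]-1-[3-(benzyloxy)phenyl]-9-[4-(benzyloxy)phenyl]-3-hydroxynon-1-ene-5,7-dione (diastereomer mixture) | OC(/C=C/c1cccc(OCc2ccccc2)c1)C(Cc1ccc(OCc2ccccc2)cc1)C(=O)C(Cc1ccc(OCc2ccccc2)cc1)C(=O)CCc1ccc(OCc2ccccc2)cc1
F3 | step 5 | 1,3,5-tris[4-(benzyloxy)benzyl]-2-{(E)-2-[3-(benzyloxy)phenyl]ethenyl}-4,6-dimethoxybenzene | COc1c(Cc2ccc(OCc3ccccc3)cc2)c(OC)c(Cc2ccc(OCc3ccccc3)cc2)c(/C=C/c2cccc(OCc3ccccc3)c2)c1Cc1ccc(OCc2ccccc2)cc1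
F4 | step 5 | 3-{2-[2,4,6-tris(4-hydroxybenzyl)-3,5-dimethoxyphenyl]ethyl}phenol | COc1c(Cc2ccc(O)cc2)c(OC)c(Cc2ccc(O)cc2)c(CCc2cccc(O)c2)c1Cc1ccc(O)cc1
F5 | step 1 | (1E,6E)-1,7-bis[4-(benzyloxy)phenyl]hepta-1,6-diene-3,5-dione | O=C(/C=C/c1ccc(OCc2ccccc2)cc1)CC(=O)/C=C/c1ccc(OCc2ccccc2)cc1
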